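**Strategy.** The cycloheptenone ring (C1, C10, C9, C8, C7, C6, C5; numbering below) is grown from a cyclopentanone (C8, C1, C5, C6, C7) that already carries the gem-dimethylcyclopropane and the complete pyran ring as a cis-fused β-keto enol lactone. Rhenium-catalysed insertion of a propargyl ether into its C1–C8 bond adds C9 and C10 (with C14) in one operation; it exploits the 1,5-relationship of the C8 ketone and the C2 carbonyl across C9=C10. The cyclopropane comes from a chiral-pool lactone, C5 from exo conjugate addition, C1 from convex-face protonation of the bicyclic dienolate, and C2 from convex-face hydride delivery to the lactone.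

Key step: step 5

Remark (numbering, 2,3-secoaromadendrane type): pyran ring O–C2–C1–C5–C4=C3; seven-membered ring C1–C10–C9–C8–C7–C6–C5; cyclopropane C6–C7–C11 (methyls C12, C13); C14 is the carbon on C10 (CHO in the target); C15 is the carbon on C4 (CH2OAc in the target). Target: (1R,2S,5R,6R,7S). TBS = tert-butyldimethylsilyl, TBDPS = tert-butyldiphenylsilyl.

Assumption: lactone 1 is taken as a purchasable single enantiomer (chiral-pool cyclopropane lactone); if not stocked, it is available from caronic anhydride by desymmetrising reduction.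

Remark: in 7 the centres C1 and C4, and in 12–17 the carbinol centre C8, are written without configuration because both epimers converge later (C4 becomes sp2 in step 4, C1 in step 5, C8 in step 12).

Step 1
Reactants: 1 (1S,5R)-6,6-dimethyl-3-oxabicyclo[3.1.0]hexan-2-one; 2 tert-butyl acetate
Product: 3 tert-butyl 3-[(1S,3R)-3-(hydroxymethyl)-2,2-dimethylcyclopropyl]-3-oxopropanoate
Conditions: 2, LDA (2.2 equiv), THF, −78 °C; then 1, −78 → −40 °C; aq. NH4Cl
Reagents that add atoms: none
Why: Claisen-type C-acylation of the lithium ester enolate by the lactone carbonyl (ring opening), the product being protected in situ as its β-keto ester enolate; no stereocentre is touched, so the cis relationship on the cyclopropane (later C7 and C6) is retained.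

Step 2
Reactants: 3 tert-butyl 3-[(1S,3R)-3-(hydroxymethyl)-2,2-dimethylcyclopropyl]-3-oxopropanoate
Product: 5 tert-butyl (1S,5R)-6,6-dimethyl-2-oxobicyclo[3.1.0]hex-3-ene-3-carboxylate, via keto aldehyde 4 (not isolated)
Conditions: TEMPO (cat.), PhI(OAc)2, CH2Cl2, rt; then piperidine (cat.), AcOH (cat.), 4 Å MS, 0 °C → rt
Reagents that add atoms: none
Why: TEMPO/PhI(OAc)2 oxidises only the primary alcohol (open form in equilibrium with the hemiketal), and the cis-disposed aldehyde then condenses with the active methylene in an intramolecular Knoevenagel reaction (five-membered ring, aldol addition then dehydration); neither cyclopropane stereocentre is enolisable.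

Step 3
Reactants: 5 tert-butyl (1S,5R)-6,6-dimethyl-2-oxobicyclo[3.1.0]hex-3-ene-3-carboxylate; 6 3-(tert-butyldimethylsilyloxy)propanal
Product: 7 tert-butyl (1S,4S,5R)-4-[1-(tert-butyldimethylsilyloxy)-3-oxopropan-2-yl]-6,6-dimethyl-2-oxobicyclo[3.1.0]hexane-3-carboxylate
Conditions: pyrrolidine (0.2 equiv), PhCO2H (0.2 equiv), CH2Cl2, 0 °C
Reagents that add atoms: none
Why: Enamine-catalysed Michael addition of the aldehyde to the doubly activated alkene; the enamine attacks C5 on the exo face, opposite the gem-dimethylcyclopropane whose endo methyl group shields the other face, which sets C5.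

Step 4
Reactants: 7 tert-butyl (1S,4S,5R)-4-[1-(tert-butyldimethylsilyloxy)-3-oxopropan-2-yl]-6,6-dimethyl-2-oxobicyclo[3.1.0]hexane-3-carboxylate
Product: 8 tricyclic β-keto enol lactone: cis-fused 3,4-dihydro-2H-pyran-2-one [O–C2(=O)–C1H–C5H–C4(CH2OTBS)=C3H] on the 6,6-dimethylbicyclo[3.1.0]hexan-2-one (C8=O bonded to C1 and C7)
Conditions: toluene (0.01 M), 110 °C, 4 Å MS
Reagents that add atoms: none
Why: Thermolysis of the tert-butyl β-keto ester releases tert-butanol and gives an acylketene, which is captured by the enol of the neighbouring aldehyde in a six-membered O-acylation (enol lactonisation); closure through the ketone oxygen would need a bridgehead enol ether, and the 5/6 fusion can only be cis, so C2 on C1 and C4 on C5 end up on the same face.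

Step 5
Reactants: 8 tricyclic β-keto enol lactone; 9 tert-butyl(diphenyl)(prop-2-yn-1-yloxy)silane
Product: 10 ring-enlarged keto enol lactone: C8(=O)–C9H2–C10(CH2OTBDPS)=C1 (alkylidene lactone; bicyclo[5.1.0]octenone fused to the dihydropyranone)
Conditions: [ReBr(CO)3(thf)]2 (2.5 mol %), BnNC (5 mol %), toluene, 80 °C
Reagents that add atoms: none
Why: The rhenium enolate of the β-keto lactone and the terminal alkyne form a rhenacycle in which the ketone carbon C8 is bonded to the terminal alkyne carbon (C9) and the metal links C1 to the internal alkyne carbon (C10); retro-aldol cleavage of the C1–C8 bond and C1–C10 reductive elimination, then tautomerisation, give 10, so that C9 and C10 are inserted into the five-membered ring. The closest known reaction type is the rhenium-catalysed insertion of terminal alkynes into the C–C bond of cyclic β-keto esters, a formal [2+2] addition/retro-aldol two-carbon ring expansion (thermal relative of the De Mayo reaction). No ring is closed end to end: the seven-membered ring arises by two-atom enlargement of the intact cyclopentanone through a transient four-membered intermediate that fragments, so no medium-ring cyclisation is needed. No new stereocentre is formed (C1 becomes sp2), and C5, C6 and C7 are not enolisable under the neutral conditions. The step needs regioselectivity in the alkyne (substituted carbon to C1), secured by Markovnikov-type carbometalation of the terminal alkyne, and selectivity for the C1–C8 bond, secured because only the 1,3-dicarbonyl unit C8/C1/C2 can enolise and undergo the retro-aldol.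

Step 6
Reactants: 10 ring-enlarged keto enol lactone
Product: 11 conjugated enone enol lactone: C8(=O)–C9H=C10(CH2OTBDPS)–C1H, lactone cis-fused (H1 cis to H5)
Conditions: Et3N (0.2 equiv), CH2Cl2, 0 °C → rt
Reagents that add atoms: none
Why: Base-catalysed conjugation of the β,γ-unsaturated ketone (dienolate formation at C9, protonation at C1) is driven by conjugation of the alkene with the ketone instead of the lactone carbonyl (as in 4-oxocyclohex-2-enecarboxylates); the proton reaches the ring-fusion carbon C1 from the convex face, syn to H5, giving the cis-fused lactone, which is also the isomer free of A(1,2) strain between C2 and the C10 substituent.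

Step 7
Reactants: 11 conjugated enone enol lactone
Product: 12 allylic alcohol (C8–OH; enol lactone, C15–OTBS and C14–OTBDPS unchanged)
Conditions: NaBH4, CeCl3·7H2O, MeOH/THF, −78 °C
Reagents that add atoms: none
Why: Luche 1,2-reduction removes the enone carbonyl chemoselectively beside the enol lactone, so that C1 is no longer vinylogously acidic and C8 cannot interfere in step 9; hydride is expected anti to the cyclopropane, but the carbinol configuration is irrelevant.

Step 8
Reactants: 12 allylic alcohol
Product: 13 C8 silyl ether (C8–OTBS; enol lactone)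
Conditions: TBSOTf, 2,6-lutidine, CH2Cl2, −78 °C
Reagents that add atoms: tert-butyldimethylsilyl trifluoromethanesulfonate, CC(C)(C)[Si](C)(C)OS(=O)(=O)C(F)(F)F
Why: Silyl ether formation at the secondary allylic alcohol with a silyl triflate and a hindered base, conditions under which the enol lactone and the other silyl ethers are inert.

Step 9
Reactants: 13 C8 silyl ether
Product: 14 anomeric acetate (C2–OAc cis to C10; enol ether C3=C4; C15–OTBS; C8–OTBS; C14–OTBDPS)
Conditions: DIBAL-H (1.2 equiv), CH2Cl2, −78 °C; then pyridine, DMAP, Ac2O, −78 → −20 °C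
Reagents that add atoms: acetic anhydride, CC(=O)OC(C)=O
Why: Reductive acetylation of a lactone: DIBAL-H adds to the enol-lactone carbonyl from the convex face (anti to C10 on C1) to give an aluminium hemiacetal, as in the reduction of iridoid enol lactones to lactols, and acylation in situ traps it with retention before ring opening, which sets C2 and keeps C3=C4 as the enol ether.

Step 10
Reactants: 14 anomeric acetate
Product: 16 diacetate (C2–OAc; C15–OAc; C8–OTBS; C14–OTBDPS), via primary alcohol 15 (not isolated)
Conditions: HF·pyridine, pyridine, THF, 0 °C; aq. NaHCO3; then Ac2O, pyridine, DMAP (cat.), CH2Cl2, 0 °C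
Reagents that add atoms: acetic anhydride, CC(=O)OC(C)=O
Why: Buffered HF·pyridine cleaves the primary TBS ether faster than the secondary TBS and the primary TBDPS ethers, and the freed primary alcohol is esterified without disturbing the anomeric acetate.

Step 11
Reactants: 16 diacetate
Product: 17 diol (C8–OH and C14–OH; C2–OAc; C15–OAc)
Conditions: HF·pyridine, pyridine, THF, rt
Reagents that add atoms: none
Why: Longer fluoride treatment removes the two remaining silyl ethers under buffered conditions that spare the acetates and the enol ether, which would not survive aqueous acid or strong base.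

Step 12
Reactants: 17 diol
Product: 18 target, (1R,2S,5R,6R,7S)-2,15-diacetoxy-8,14-dioxo compound
Conditions: MnO2 (activated, excess), CH2Cl2, rt
Reagents that add atoms: none
Why: MnO2 oxidises both allylic alcohols (secondary C8 to the enone, primary C14 to the enal) under neutral conditions that leave both acetates, the enol ether and the γ-stereocentre C1 untouched.

**Compound list**
1 | (1S,5R)-6,6-dimethyl-3-oxabicyclo[3.1.0]hexan-2-one | O=C1OC[C@@H]2[C@H]1C2(C)C | starting material
2 | tert-butyl acetate | CC(=O)OC(C)(C)C | starting material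
3 | tert-butyl 3-[(1S,3R)-3-(hydroxymethyl)-2,2-dimethylcyclopropyl]-3-oxopropanoate | CC(C)(C)OC(=O)CC(=O)[C@H]1[C@@H](CO)C1(C)C | intermediate
4 | tert-butyl 3-[(1S,3R)-3-formyl-2,2-dimethylcyclopropyl]-3-oxopropanoate | CC(C)(C)OC(=O)CC(=O)[C@H]1[C@@H](C=O)C1(C)C | intermediate
5 | tert-butyl (1S,5R)-6,6-dimethyl-2-oxobicyclo[3.1.0]hex-3-ene-3-carboxylate | CC(C)(C)OC(=O)C1=C[C@@H]2[C@H](C1=O)C2(C)C | intermediate
6 | 3-(tert-butyldimethylsilyloxy)propanal | O=CCCO[Si](C)(C)C(C)(C)C | starting material
7 | tert-butyl (1S,4S,5R)-4-[1-(tert-butyldimethylsilyloxy)-3-oxopropan-2-yl]-6,6-dimethyl-2-oxobicyclo[3.1.0]hexane-3-carboxylate (epimers at C3 and at the side-chain carbon) | CC(C)(C)OC(=O)C1C(=O)[C@H]2[C@@H]([C@H]1C(CO[Si](C)(C)C(C)(C)C)C=O)C2(C)C | intermediate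
8 | tricyclic β-keto enol lactone (cis-fused dihydropyranone on the bicyclo[3.1.0]hexanone; C15–OTBS) | O=C1OC=C(CO[Si](C)(C)C(C)(C)C)[C@@H]2[C@@H]3[C@H](C(=O)[C@H]12)C3(C)C | intermediate
9 | tert-butyl(diphenyl)(prop-2-yn-1-yloxy)silane | C#CCO[Si](c1ccccc1)(c1ccccc1)C(C)(C)C | starting material
10 | ring-enlarged keto enol lactone (C10=C1; C9H2; C8=O; C14–OTBDPS; C15–OTBS) | O=C1OC=C(CO[Si](C)(C)C(C)(C)C)[C@@H]2[C@@H]3[C@H](C(=O)CC(CO[Si](c4ccccc4)(c5ccccc5)C(C)(C)C)=C12)C3(C)C | intermediate
11 | conjugated enone enol lactone (C9=C10; C1–H cis to H5) | O=C1OC=C(CO[Si](C)(C)C(C)(C)C)[C@@H]2[C@@H]3[C@H](C(=O)C=C(CO[Si](c4ccccc4)(c5ccccc5)C(C)(C)C)[C@H]12)C3(C)C | intermediate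
12 | C8 allylic alcohol of 11 | O=C1OC=C(CO[Si](C)(C)C(C)(C)C)[C@@H]2[C@@H]3[C@H](C(O)C=C(CO[Si](c4ccccc4)(c5ccccc5)C(C)(C)C)[C@H]12)C3(C)C | intermediate
13 | C8 TBS ether of 12 | O=C1OC=C(CO[Si](C)(C)C(C)(C)C)[C@@H]2[C@@H]3[C@H](C(O[Si](C)(C)C(C)(C)C)C=C(CO[Si](c4ccccc4)(c5ccccc5)C(C)(C)C)[C@H]12)C3(C)C | intermediate
14 | anomeric acetate (C2–OAc; C15–OTBS; C8–OTBS; C14–OTBDPS) | CC(C)(C)[Si](C)(C)OCC1=CO[C@@H](OC(C)=O)[C@H]2C(CO[Si](c4ccccc4)(c5ccccc5)C(C)(C)C)=CC(O[Si](C)(C)C(C)(C)C)[C@H]3[C@@H]([C@@H]12)C3(C)C | intermediate
15 | C15 primary alcohol of 14 | OCC1=CO[C@@H](OC(C)=O)[C@H]2C(CO[Si](c4ccccc4)(c5ccccc5)C(C)(C)C)=CC(O[Si](C)(C)C(C)(C)C)[C@H]3[C@@H]([C@@H]12)C3(C)C | intermediate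
16 | diacetate (C2–OAc; C15–OAc; C8–OTBS; C14–OTBDPS) | CC(=O)OCC1=CO[C@@H](OC(C)=O)[C@H]2C(CO[Si](c4ccccc4)(c5ccccc5)C(C)(C)C)=CC(O[Si](C)(C)C(C)(C)C)[C@H]3[C@@H]([C@@H]12)C3(C)C | intermediate
17 | diol diacetate (C8–OH; C14–OH) | CC(=O)OCC1=CO[C@@H](OC(C)=O)[C@H]2C(CO)=CC(O)[C@H]3[C@@H]([C@@H]12)C3(C)C | intermediate
18 | target | CC(=O)OCC1=CO[C@@H](OC(C)=O)[C@H]2C(C=O)=CC(=O)[C@H]3[C@@H]([C@@H]12)C3(C)C | target

**Totals.** 12 steps; longest linear sequence 12 steps (2, 6 and 9 are purchased building blocks).

**Steps most likely to fail**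

Step 5 (key step). The rhenium enolate may not engage the alkyne at the hindered ring-fusion carbon, may stop at C-alkenylation without C–C cleavage, or the catalyst may open the enol lactone. The fallback sets out from 8 and 9 and returns at 10. Alkyne 9 is lithiated (n-BuLi) and acylated with allyl chloroformate to allyl 4-(tert-butyldiphenylsilyloxy)but-2-ynoate F1. With Cs2CO3 in MeCN, 8 adds through C1 to the alkyne carbon bearing the silyloxymethyl group, the vinyl anion closes onto C8, and retro-aldol opening of the cyclobutene alkoxide gives the ring-enlarged C9-allyloxycarbonyl keto lactone F2 (the classical base-mediated two-carbon expansion of β-keto esters with acetylenic esters). Pd(PPh3)4 and morpholine then remove the allyl ester with decarboxylation to give 10.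

Step 4. The acylketene may be consumed intermolecularly (dimerisation, oligomerisation), or the β-silyloxy aldehyde may lose silanol before O-acylation. The fallback sets out from 7 and returns at 10; it closes the lactone after ring enlargement from a free acid instead. The aldehyde of 7 is protected with HC(OMe)3 and PPTS as the dimethyl acetal F3. The rhenium-catalysed insertion of 9 is run on this ordinary cyclic β-keto ester to give the ring-enlarged tert-butyl enoate F4. ZnBr2 cleaves the tert-butyl ester and PPTS in wet acetone the acetal, giving the formyl acid F5. Ac2O/NaOAc dehydrates its cyclic pseudo-acid to the enol lactone 10 (which may already be conjugated to 11 under these conditions).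

Step 9. The aluminium hemiacetal of the enol lactone may collapse with ring opening and over-reduction before it is acylated, or acylation may give the other anomer. The fallback sets out from 13 and returns at 14. DIBAL-H at −78 °C with Rochelle-salt work-up gives the isolated lactol F6. Cl3CCN with K2CO3 converts it into the kinetic (equatorial, trans to C10) trichloroacetimidate F7. Acetic acid in CH2Cl2 then displaces the imidate with inversion to give the C2 acetate 14.

**Further compounds**
F1 | step 5 | allyl 4-(tert-butyldiphenylsilyloxy)but-2-ynoate | C=CCOC(=O)C#CCO[Si](c1ccccc1)(c1ccccc1)C(C)(C)C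
F2 | step 5 | ring-enlarged C9-allyloxycarbonyl keto enol lactone | O=C1OC=C(CO[Si](C)(C)C(C)(C)C)[C@@H]2[C@@H]3[C@H](C(=O)C(C(=O)OCC=C)C(CO[Si](c4ccccc4)(c5ccccc5)C(C)(C)C)=C12)C3(C)C
F3 | step 4 | dimethyl acetal of 7 | CC(C)(C)OC(=O)C1C(=O)[C@H]2[C@@H]([C@H]1C(CO[Si](C)(C)C(C)(C)C)C(OC)OC)C2(C)C
F4 | step 4 | ring-enlarged tert-butyl enoate acetal | CC(C)(C)OC(=O)C1=C(CO[Si](c3ccccc3)(c4ccccc4)C(C)(C)C)CC(=O)[C@H]2[C@@H]([C@H]1C(CO[Si](C)(C)C(C)(C)C)C(OC)OC)C2(C)C
F5 | step 4 | ring-enlarged formyl acid | OC(=O)C1=C(CO[Si](c3ccccc3)(c4ccccc4)C(C)(C)C)CC(=O)[C@H]2[C@@H]([C@H]1C(CO[Si](C)(C)C(C)(C)C)C=O)C2(C)C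
F6 | step 9 | lactol from 13 (anomers) | CC(C)(C)[Si](C)(C)OCC1=COC(O)[C@H]2C(CO[Si](c4ccccc4)(c5ccccc5)C(C)(C)C)=CC(O[Si](C)(C)C(C)(C)C)[C@H]3[C@@H]([C@@H]12)C3(C)C
F7 | step 9 | trichloroacetimidate of F6 (C2–O trans to C10) | CC(C)(C)[Si](C)(C)OCC1=CO[C@H](OC(=N)C(Cl)(Cl)Cl)[C@H]2C(CO[Si](c4ccccc4)(c5ccccc5)C(C)(C)C)=CC(O[Si](C)(C)C(C)(C)C)[C@H]3[C@@H]([C@@H]12)C3(C)C
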